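**Plan**
- Retrosynthesis: the O3–S and O7–S bonds are cut first, then ring B is opened across C1'–C2' and C5'–C6' into a chromone bearing an ethynyl group on C2 and a 2,3-bis(silyloxy)butadiene.
- The alkyne is then cut at C2–C(sp) (Sonogashira), O3 is removed from C3, and ring C is cut at O1–C2/C2–C3 back to phloroacetophenone plus a one-carbon unit.
- Enabling feature: ring B carries its two oxygens on the adjacent carbons C3' and C4', opposite the C1'–C6' edge. These are the two inner carbons of a butadiene whose termini (C2', C5') add across a C1'≡C6' alkyne attached to C2 of ring C.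
- Forward: ring A is bought; ring C is closed (enaminone cyclisation); O3 is added by epoxidation/isomerisation; the alkyne is attached at C2; ring B is built last by [4+2] addition and dehydrogenation; then debenzylation, 3,7-disulfation and desilylation.
- Stereochemistry: the target has no stereocentre. Only the transient epoxide 5 is chiral (racemic), and its centres disappear on isomerisation.

Key step: step 9

Assumption: the target is drawn as the free bis(hydrogen sulfate). Sulfates 18 and 19 are written in this neutral form but would be handled as salts (pyridinium, then potassium), the free acid being released only by brief H+ ion exchange at 0 °C.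

**Route**

Step 1
Reactants: 1 2',4',6'-trihydroxyacetophenone
Product: 2 1-[2,4-bis(benzyloxy)-6-hydroxyphenyl]ethan-1-one
Conditions: BnBr (2.1 equiv), K2CO3, DMF, 0 °C → rt
Reagents that add atoms: benzyl bromide, BrCc1ccccc1
Why: Williamson O-benzylation alkylates the para and one ortho phenol, while the remaining ortho OH, held in a hydrogen bond to the ketone, stays free for the later ring closure.

Step 2
Reactants: 2 1-[2,4-bis(benzyloxy)-6-hydroxyphenyl]ethan-1-one
Product: 4 5,7-bis(benzyloxy)-4H-chromen-4-one, via enaminone 3 (not isolated)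
Conditions: DMF-DMA (3 equiv), toluene, 100 °C; then conc. HCl, CH2Cl2, 40 °C
Reagents that add atoms: N,N-dimethylformamide dimethyl acetal, COC(OC)N(C)C
Why: Enaminone condensation of the methyl ketone, then acid-promoted intramolecular oxa-Michael addition of the free phenol with loss of dimethylamine (enaminone route to chromones), closes ring C under conditions that benzyl ethers tolerate.

Step 3
Reactants: 4 5,7-bis(benzyloxy)-4H-chromen-4-one
Product: 6 5,7-bis(benzyloxy)-3-hydroxy-4H-chromen-4-one, via chromone epoxide 5 (not isolated)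
Conditions: DMDO (acetone solution, ca. 3 equiv in portions), CH2Cl2, 0 °C → rt; then p-TsOH·H2O (cat.), CH2Cl2, rt
Reagents that add atoms: dimethyldioxirane, CC1(C)OO1
Why: Dioxirane epoxidation of C2=C3 followed by acid-catalysed epoxide isomerisation (opening at C2 to the O1-stabilised oxocarbenium ion, then loss of H3), the sequence used to convert flavones into flavonols, installs O3 without touching the benzyl ethers.

Step 4
Reactants: 6 5,7-bis(benzyloxy)-3-hydroxy-4H-chromen-4-one
Product: 7 3,5,7-tris(benzyloxy)-4H-chromen-4-one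
Conditions: BnBr (1.2 equiv), K2CO3, DMF, rt
Reagents that add atoms: benzyl bromide, BrCc1ccccc1
Why: Williamson etherification of the acidic enolic 3-OH, the only free hydroxyl, should proceed readily with carbonate base.

Step 5
Reactants: 7 3,5,7-tris(benzyloxy)-4H-chromen-4-one
Product: 9 3,5,7-tris(benzyloxy)-2-iodo-4H-chromen-4-one, via bis(chromon-2-yl)zinc 8 (not isolated)
Conditions: TMP2Zn·2MgCl2·2LiCl (0.6 equiv), THF, −30 °C → rt; then I2 (1.3 equiv), THF, 0 °C
Reagents that add atoms: iodine, II
Why: Directed metalation with a TMP–zinc base, assisted by MgCl2 coordination at the C4 carbonyl, removes the only pyranone C–H (C2, flanked by O1 and the 3-benzyloxy group) to give a diorganozinc that does not add to unreacted chromone, and iodolysis then gives the 2-iodide.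

Step 6
Reactants: 9 3,5,7-tris(benzyloxy)-2-iodo-4H-chromen-4-one; 10 trimethylsilylacetylene
Product: 11 3,5,7-tris(benzyloxy)-2-[(trimethylsilyl)ethynyl]-4H-chromen-4-one
Conditions: PdCl2(PPh3)2 (3 mol %), CuI (5 mol %), Et3N (3 equiv), THF, rt
Reagents that add atoms: none
Why: Sonogashira coupling should be fast at room temperature because the 2-iodochromone is a vinylogous acyl iodide, and a tertiary amine base cannot substitute C2 by addition–elimination.

Step 7
Reactants: 11 3,5,7-tris(benzyloxy)-2-[(trimethylsilyl)ethynyl]-4H-chromen-4-one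
Product: 12 3,5,7-tris(benzyloxy)-2-ethynyl-4H-chromen-4-one
Conditions: TBAF (1.1 equiv), AcOH (1.5 equiv), THF, −20 → 0 °C
Reagents that add atoms: none
Why: Fluoride-mediated protodesilylation of the alkynylsilane, buffered with acetic acid so that no nucleophile adds to the ynenone or opens the pyranone ring.

Step 8
Reactants: 13 butane-2,3-dione
Product: 14 2,3-bis(tert-butyldimethylsilyloxy)buta-1,3-diene
Conditions: TBSOTf (2.2 equiv), Et3N (3 equiv), CH2Cl2, 0 °C → rt
Reagents that add atoms: tert-butyldimethylsilyl trifluoromethanesulfonate, CC(C)(C)[Si](C)(C)OS(=O)(=O)C(F)(F)F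
Why: Double soft enolisation and O-silylation of the 1,2-diketone with a silyl triflate and tertiary amine (silyl enol ether formation) gives the symmetric 2,3-dioxygenated diene.

Step 9
Reactants: 12 3,5,7-tris(benzyloxy)-2-ethynyl-4H-chromen-4-one; 14 2,3-bis(tert-butyldimethylsilyloxy)buta-1,3-diene
Product: 16 3,5,7-tris(benzyloxy)-2-[3,4-bis(tert-butyldimethylsilyloxy)phenyl]-4H-chromen-4-one, via cyclohexa-1,4-diene cycloadduct 15 (not isolated)
Conditions: CoBr2(dppe) (10 mol %), Zn (20 mol %), ZnI2 (20 mol %), 14 (1.3 equiv), CH2Cl2, rt; then DDQ (1.5 equiv), same flask, 0 °C → rt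
Reagents that add atoms: none
Why: A dppe-ligated Co(I) species formed from CoBr2(dppe), Zn and ZnI2 binds the diene and the terminal alkyne, couples them oxidatively to a cobaltacycle and reductively eliminates the 1,4-cyclohexadiene 15, after which DDQ abstracts a hydride from a doubly allylic CH2 and proton loss aromatises ring B with both silyl ethers in place. The closest known reaction type is the cobalt-catalysed neutral Diels–Alder reaction of terminal aryl alkynes with 2-silyloxy- and 2,3-disubstituted butadienes followed by DDQ dehydrogenation to biaryls. Ring B closes as a six-membered carbocycle by intermolecular [4+2] annulation in which the diene termini become C2' and C5' and bond to the alkyne carbons C1' and C6'. No stereocentre is created, and the two sp3 carbons of 15 are erased on aromatisation. The step needs the alkyne to react in preference to the tetrasubstituted, donor-flanked C2=C3 bond and cross-addition to beat alkyne trimerisation, which the metal's preference for alkyne–diene pairing and an excess of the symmetric diene (no regiochemical question) should secure, helped by conjugation of the alkyne with C2=C3–C4=O. Benzyl ethers are inert to DDQ at room temperature without irradiation.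

Step 10
Reactants: 16 3,5,7-tris(benzyloxy)-2-[3,4-bis(tert-butyldimethylsilyloxy)phenyl]-4H-chromen-4-one
Product: 17 2-[3,4-bis(tert-butyldimethylsilyloxy)phenyl]-3,5,7-trihydroxy-4H-chromen-4-one
Conditions: H2 (1 atm), 10% Pd/C, EtOAc/THF, rt
Reagents that add atoms: none
Why: Catalytic hydrogenolysis cleaves the three benzyl ethers, while the aryl silyl ethers and the tetrasubstituted C2=C3 bond of the flavonol are untouched in an aprotic solvent, as in routine debenzylation of protected flavonols.

Step 11
Reactants: 17 2-[3,4-bis(tert-butyldimethylsilyloxy)phenyl]-3,5,7-trihydroxy-4H-chromen-4-one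
Product: 18 2-[3,4-bis(tert-butyldimethylsilyloxy)phenyl]-5-hydroxy-4-oxo-4H-chromene-3,7-diyl bis(hydrogen sulfate) (formed as the bis-pyridinium salt)
Conditions: SO3·pyridine (6 equiv), pyridine, rt → 40 °C; Sephadex LH-20
Reagents that add atoms: sulfur trioxide–pyridine complex, [O-]S(=O)(=O)[n+]1ccccc1
Why: O-Sulfonation with a sulfur trioxide–amine complex converts the acidic 7-OH and the enolic 3-OH, whereas the 5-OH, held in a strong six-membered hydrogen bond to the C4 carbonyl, is the least reactive hydroxyl of a flavonol and should stay free when reagent excess and temperature are limited.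

Step 12
Reactants: 18 2-[3,4-bis(tert-butyldimethylsilyloxy)phenyl]-5-hydroxy-4-oxo-4H-chromene-3,7-diyl bis(hydrogen sulfate)
Product: 19 quercetin 3,7-di-O-sulfate
Conditions: KHF2 (5 equiv), MeOH, rt; Sephadex LH-20 (dipotassium salt); Dowex 50W (H+), H2O, 0 °C for the free acid
Reagents that add atoms: none
Why: Bifluoride-induced cleavage of phenolic silyl ethers is selective and only mildly acidic, so the aryl sulfate monoesters (stable to fluoride, labile only to strong acid) and the oxidation-prone catechol should survive.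

**Compound list**

1 | 2',4',6'-trihydroxyacetophenone | CC(=O)c1c(O)cc(O)cc1O | starting material
2 | 1-[2,4-bis(benzyloxy)-6-hydroxyphenyl]ethan-1-one | CC(=O)c1c(O)cc(OCc2ccccc2)cc1OCc1ccccc1 | intermediate
3 | (E)-1-[2,4-bis(benzyloxy)-6-hydroxyphenyl]-3-(dimethylamino)prop-2-en-1-one | CN(C)/C=C/C(=O)c1c(O)cc(OCc2ccccc2)cc1OCc1ccccc1 | intermediate
4 | 5,7-bis(benzyloxy)-4H-chromen-4-one | O=c1ccoc2cc(OCc3ccccc3)cc(OCc3ccccc3)c12 | intermediate
5 | 5,7-bis(benzyloxy)-2,3-epoxychroman-4-one (cis-fused, racemic; one enantiomer drawn) | O=C1[C@@H]2O[C@@H]2Oc2cc(OCc3ccccc3)cc(OCc3ccccc3)c12 | intermediate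
6 | 5,7-bis(benzyloxy)-3-hydroxy-4H-chromen-4-one | O=c1c(O)coc2cc(OCc3ccccc3)cc(OCc3ccccc3)c12 | intermediate
7 | 3,5,7-tris(benzyloxy)-4H-chromen-4-one | O=c1c(OCc2ccccc2)coc2cc(OCc3ccccc3)cc(OCc3ccccc3)c12 | intermediate
8 | bis[3,5,7-tris(benzyloxy)-4-oxo-4H-chromen-2-yl]zinc (MgCl2/LiCl-complexed) | [Zn](c1oc2cc(OCc3ccccc3)cc(OCc3ccccc3)c2c(=O)c1OCc1ccccc1)c1oc2cc(OCc3ccccc3)cc(OCc3ccccc3)c2c(=O)c1OCc1ccccc1 | intermediate
9 | 3,5,7-tris(benzyloxy)-2-iodo-4H-chromen-4-one | O=c1c(OCc2ccccc2)c(I)oc2cc(OCc3ccccc3)cc(OCc3ccccc3)c12 | intermediate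
10 | trimethylsilylacetylene | C#C[Si](C)(C)C | starting material
11 | 3,5,7-tris(benzyloxy)-2-[(trimethylsilyl)ethynyl]-4H-chromen-4-one | O=c1c(OCc2ccccc2)c(C#C[Si](C)(C)C)oc2cc(OCc3ccccc3)cc(OCc3ccccc3)c12 | intermediate
12 | 3,5,7-tris(benzyloxy)-2-ethynyl-4H-chromen-4-one | C#Cc1oc2cc(OCc3ccccc3)cc(OCc3ccccc3)c2c(=O)c1OCc1ccccc1 | intermediate
13 | butane-2,3-dione | CC(=O)C(C)=O | starting material
14 | 2,3-bis(tert-butyldimethylsilyloxy)buta-1,3-diene | C=C(O[Si](C)(C)C(C)(C)C)C(=C)O[Si](C)(C)C(C)(C)C | intermediate
15 | 3,5,7-tris(benzyloxy)-2-[4,5-bis(tert-butyldimethylsilyloxy)cyclohexa-1,4-dien-1-yl]-4H-chromen-4-one | O=c1c(OCc2ccccc2)c(C2=CCC(O[Si](C)(C)C(C)(C)C)=C(O[Si](C)(C)C(C)(C)C)C2)oc2cc(OCc3ccccc3)cc(OCc3ccccc3)c12 | intermediate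
16 | 3,5,7-tris(benzyloxy)-2-[3,4-bis(tert-butyldimethylsilyloxy)phenyl]-4H-chromen-4-one | O=c1c(OCc2ccccc2)c(-c2ccc(O[Si](C)(C)C(C)(C)C)c(O[Si](C)(C)C(C)(C)C)c2)oc2cc(OCc3ccccc3)cc(OCc3ccccc3)c12 | intermediate
17 | 2-[3,4-bis(tert-butyldimethylsilyloxy)phenyl]-3,5,7-trihydroxy-4H-chromen-4-one | O=c1c(O)c(-c2ccc(O[Si](C)(C)C(C)(C)C)c(O[Si](C)(C)C(C)(C)C)c2)oc2cc(O)cc(O)c12 | intermediate
18 | 2-[3,4-bis(tert-butyldimethylsilyloxy)phenyl]-5-hydroxy-4-oxo-4H-chromene-3,7-diyl bis(hydrogen sulfate) | O=c1c(OS(=O)(=O)O)c(-c2ccc(O[Si](C)(C)C(C)(C)C)c(O[Si](C)(C)C(C)(C)C)c2)oc2cc(OS(=O)(=O)O)cc(O)c12 | intermediate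
19 | quercetin 3,7-di-O-sulfate | O=c1c(OS(=O)(=O)O)c(-c2ccc(O)c(O)c2)oc2cc(OS(=O)(=O)O)cc(O)c12 | target

**Step count:** 12 steps in total. Longest linear sequence: 11 steps (steps 1–7 and 9–12, from 1); step 8 is a one-step side branch.

**Steps most likely to fail**

1. Step 9. The cobalt or zinc centre may be sequestered by chelation between the C4 carbonyl and the neighbouring oxygens. The alkyne may trimerise faster than it adds the bulky diene, or a silyl group may be lost from the oxocarbenium-type cation during dehydrogenation. The fallback gives up the cycloaddition in favour of a biaryl coupling. It sets out from 7 and returns at 16. 4-Bromocatechol is bis-silylated (TBSCl, imidazole, DMF) to 4-bromo-1,2-bis(tert-butyldimethylsilyloxy)benzene F1. Chromone 7 is zincated at C2 to 8 as in step 5, and 8 is cross-coupled with F1 in a Negishi reaction (Pd(OAc)2, SPhos, THF, 50 °C), which should give 16 directly.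

2. Step 11. Sulfation may stall at the hindered, hydrogen-bonded enolic 3-OH, or overrun onto O5 when forced, leaving salt mixtures that are hard to separate. The fallback uses protected, neutral sulfate diesters that can be chromatographed on silica. It sets out from 17 and returns at 18. Treatment of 17 with 2,2,2-trichloroethyl chlorosulfate (2.2 equiv), Et3N and DMAP in THF at 0 °C should give 2-[3,4-bis(tert-butyldimethylsilyloxy)phenyl]-5-hydroxy-4-oxo-4H-chromene-3,7-diyl bis(2,2,2-trichloroethyl) bis(sulfate) F2. Reductive removal of the trichloroethyl groups with zinc dust and ammonium formate in MeOH then releases 18 as its ammonium salt.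

3. Step 5. Metalation may be incomplete or misdirected (ring-A C–H between two oxygens, or a benzylic CH2), or the 2-iodide may decompose by addition–elimination at C2 during isolation. The fallback forms the C2–alkyne bond by conjugate addition instead of C–H metalation and cross-coupling. It sets out from 7 and returns at 11. TBSOTf-promoted conjugate alkynylation of 7 with the copper acetylide of 10 (CuI, iPr2NEt, CH2Cl2, −40 °C → rt) should give racemic 3,5,7-tris(benzyloxy)-4-(tert-butyldimethylsilyloxy)-2-[(trimethylsilyl)ethynyl]-2H-chromene F3. Dehydrogenation of this silyl enol ether with DDQ (hydride loss from C2, then desilylation on work-up) restores the chromone and delivers 11.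

**Further compounds**

F1 | step 9 | 4-bromo-1,2-bis(tert-butyldimethylsilyloxy)benzene | CC(C)(C)[Si](C)(C)Oc1ccc(Br)cc1O[Si](C)(C)C(C)(C)C
F2 | step 11 | 2-[3,4-bis(tert-butyldimethylsilyloxy)phenyl]-5-hydroxy-4-oxo-4H-chromene-3,7-diyl bis(2,2,2-trichloroethyl) bis(sulfate) | O=c1c(OS(=O)(=O)OCC(Cl)(Cl)Cl)c(-c2ccc(O[Si](C)(C)C(C)(C)C)c(O[Si](C)(C)C(C)(C)C)c2)oc2cc(OS(=O)(=O)OCC(Cl)(Cl)Cl)cc(O)c12
F3 | step 5 | 3,5,7-tris(benzyloxy)-4-(tert-butyldimethylsilyloxy)-2-[(trimethylsilyl)ethynyl]-2H-chromene (racemic) | C[Si](C)(C)C#CC1Oc2cc(OCc3ccccc3)cc(OCc3ccccc3)c2C(O[Si](C)(C)C(C)(C)C)=C1OCc1ccccc1
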